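**Retrosynthetic overview**

1. Target 22 comes from 21 by removal of the two benzyl ethers on rings B and C.
2. Ring A of 21 is read as a folded tetraketide: the ring carbon bearing C1' is C2 of the methyl 3,5,7-trioxononanoate 20, whose C7 already carries the 4-methoxyphenethyl group. The cut is the ring bond between the acyl-bearing carbon (C6) and the neighbouring C–OH carbon (C1, the ester carbon). Ring A is the only ring built and is formed last; rings B, C and the anisyl ring are bought.
3. 20 comes from γ-acylation of the dianion of the 2-substituted acetoacetate 13 with the ketal-protected Weinreb amide 18, then deketalisation; 13 comes from C-acetylation of ester 12.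
4. 12 comes from [Rh(OH)(cod)]2/(R)-BINAP-catalysed conjugate arylation of the (E)-γ,δ-dimethyl enoate 10 (sets C1'); 10 comes from alcohol 8 by oxidation and Wittig olefination.
5. 8 comes from aryl Grignard opening of the C2-symmetric cyclic sulfate 5 of (2R,3R)-2,3-dimethylbutane-1,4-diol 3, which comes from oxidative homocoupling of two molecules of the propionyl oxazolidinone 1 (sets C2' and C3').

Key step: step 13

Assumption: the facial sense in step 6 is taken from the crotonate case, where the catalyst formed from [Rh(OH)(cod)]2 and (S)-BINAP delivers aryl to the β-re face of an (E)-enoate; (R)-BINAP is therefore chosen for β-si delivery to 10, which gives 3R in 12.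
Assumption: metal enolates, polyanions and tautomers of a numbered compound that are generated in the flask are treated as forms of that compound and carry no number of their own.
Remark: step 1 is a dimerisation in which two molecules of 1 give one molecule of 2; the second molecule of 1 is entered on the line of the reagents that add atoms.

**Route**

Step 1
Reactants: 1 (4S)-4-isopropyl-3-propanoyl-1,3-oxazolidin-2-one
Product: 2 (4S,4'S)-3,3'-[(2R,3R)-2,3-dimethylbutanedioyl]bis(4-isopropyl-1,3-oxazolidin-2-one)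
Conditions: LiN(iPr)2 (1.05 equiv per imide), THF, −78 °C; TiCl4 (1.1 equiv per imide), −78 °C → rt; two molecules of 1 per molecule of 2
Reagents that add atoms: (4S)-4-isopropyl-3-propanoyl-1,3-oxazolidin-2-one (second molecule of 1), CCC(=O)N1[C@@H](C(C)C)COC1=O
Why: Oxidative enolate homocoupling, in which the lithium Z-enolate of each of the two molecules of 1 is transmetallated with TiCl4, electron transfer to the metal gives trivalent titanium and α-acyl radicals that dimerise, each on the face away from the isopropyl group of its own auxiliary, so that both new centres (later C2' and C3') form R and the threo, C2-symmetric bis-imide should predominate.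

Step 2
Reactants: 2 (4S,4'S)-3,3'-[(2R,3R)-2,3-dimethylbutanedioyl]bis(4-isopropyl-1,3-oxazolidin-2-one)
Product: 3 (2R,3R)-2,3-dimethylbutane-1,4-diol
Conditions: LiBH4, THF/MeOH, 0 °C → rt
Reagents that add atoms: none
Why: Hydride reduction of N-acyl oxazolidinones at the exocyclic carbonyl expels both auxiliaries and should give the C2-symmetric diol without epimerisation.

Step 3
Reactants: 3 (2R,3R)-2,3-dimethylbutane-1,4-diol
Product: 5 (5R,6R)-5,6-dimethyl-1,3,2-dioxathiepane 2,2-dioxide, via cyclic sulfite 4 (not isolated)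
Conditions: SOCl2, Et3N, CH2Cl2, 0 °C; then RuCl3·H2O (cat.), NaIO4, MeCN/H2O, 0 °C
Reagents that add atoms: thionyl chloride, O=S(Cl)Cl; sodium periodate, [Na+].[O-]I(=O)(=O)=O
Why: Cyclic sulfite formation followed by RuO4-catalysed oxidation at sulfur (standard cyclic sulfate synthesis) activates both primary carbons, which are homotopic through the C2 axis, so no end-differentiation problem arises.

Step 4
Reactants: 5 (5R,6R)-5,6-dimethyl-1,3,2-dioxathiepane 2,2-dioxide; 6 4-(benzyloxy)phenylmagnesium bromide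
Product: 8 (2R,3S)-4-[4-(benzyloxy)phenyl]-2,3-dimethylbutan-1-ol, via alkyl sulfate salt 7 (not isolated)
Conditions: CuI (10 mol%), THF, −30 °C → rt; then H2SO4 (cat.), H2O (2 equiv), THF, rt
Reagents that add atoms: none
Why: CuI-catalysed SN2 alkylation of the aryl Grignard reagent by the cyclic sulfate opens the ring only once, because the alkyl sulfate anion formed is no longer an electrophile, and acid-catalysed hydrolysis of that monoester (S–O cleavage) should free the alcohol; attack at either carbon gives the same compound.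

Step 5
Reactants: 8 (2R,3S)-4-[4-(benzyloxy)phenyl]-2,3-dimethylbutan-1-ol
Product: 10 methyl (2E,4R,5S)-6-[4-(benzyloxy)phenyl]-4,5-dimethylhex-2-enoate, via aldehyde 9 (not isolated)
Conditions: (COCl)2, DMSO, CH2Cl2, −78 °C; Et3N; then Ph3P=CHCO2Me, −78 °C → rt
Reagents that add atoms: methyl (triphenylphosphoranylidene)acetate, COC(=O)C=P(c1ccccc1)(c1ccccc1)c1ccccc1
Why: Swern oxidation with in situ Wittig olefination by the stabilised ylide (E-selective) avoids isolating the α-branched aldehyde, so C2' should not epimerise.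

Step 6
Reactants: 10 methyl (2E,4R,5S)-6-[4-(benzyloxy)phenyl]-4,5-dimethylhex-2-enoate; 11 4-(benzyloxy)phenylboronic acid
Product: 12 methyl (3R,4R,5S)-3,6-bis[4-(benzyloxy)phenyl]-4,5-dimethylhexanoate
Conditions: [Rh(OH)(cod)]2 (3 mol%), (R)-BINAP (6.6 mol%), 11 (2.5 equiv), 1,4-dioxane/H2O 10:1, 60 °C
Reagents that add atoms: none
Why: Hayashi–Miyaura asymmetric 1,4-addition catalysed by [Rh(OH)(cod)]2/(R)-BINAP, in which the aryl–rhodium species inserts the enoate on the β-si face selected by (R)-BINAP and water protonates the rhodium enolate, so that C1' is set as 3R under catalyst control over the modest bias of the γ-methyl centre.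

Step 7
Reactants: 12 methyl (3R,4R,5S)-3,6-bis[4-(benzyloxy)phenyl]-4,5-dimethylhexanoate
Product: 13 methyl (2RS,3S,4R,5S)-2-acetyl-3,6-bis[4-(benzyloxy)phenyl]-4,5-dimethylhexanoate
Conditions: LiN(iPr)2 (1.1 equiv), THF, −78 °C; MeC(O)N(OMe)Me (2 equiv), −78 → 0 °C; aq. NH4Cl
Reagents that add atoms: N-methoxy-N-methylacetamide, CC(=O)N(C)OC
Why: Crossed Claisen condensation of the ester lithium enolate with a Weinreb amide, whose chelated tetrahedral adduct persists until work-up and so prevents proton transfer from the product and double acylation; the C2 epimers are of no consequence because C2 becomes an arene carbon.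

Step 8
Reactants: 14 3-(4-methoxyphenyl)propanoic acid
Product: 16 methyl 5-(4-methoxyphenyl)-3-oxopentanoate, via acyl imidazole 15 (not isolated)
Conditions: 1,1'-carbonyldiimidazole, THF, rt; then KO2CCH2CO2Me, MgCl2, Et3N, THF, rt → 50 °C; 1 M aq. HCl
Reagents that add atoms: potassium methyl malonate, [K+].[O-]C(=O)CC(=O)OC
Why: Masamune–Brooks homologation, in which the acyl imidazole C-acylates the magnesium enolate of the malonate half-ester with loss of CO2.

Step 9
Reactants: 16 methyl 5-(4-methoxyphenyl)-3-oxopentanoate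
Product: 17 methyl 2-{2-[2-(4-methoxyphenyl)ethyl]-1,3-dioxolan-2-yl}acetate
Conditions: HOCH2CH2OH, TsOH (cat.), toluene, reflux, Dean–Stark
Reagents that add atoms: ethylene glycol, OCCO
Why: Acid-catalysed ketalisation with azeotropic removal of water masks the future C7 ketone, so that this position can be neither enolised nor attacked in step 11.

Step 10
Reactants: 17 methyl 2-{2-[2-(4-methoxyphenyl)ethyl]-1,3-dioxolan-2-yl}acetate
Product: 18 N-methoxy-2-{2-[2-(4-methoxyphenyl)ethyl]-1,3-dioxolan-2-yl}-N-methylacetamide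
Conditions: MeNHOMe·HCl, iPrMgCl, THF, −20 → 0 °C
Reagents that add atoms: N,O-dimethylhydroxylamine hydrochloride, CNOC.Cl
Why: Direct aminolysis of the ester by the chloromagnesium amide of N,O-dimethylhydroxylamine (Weinreb amide formation); the ketal is inert to the base.

Step 11
Reactants: 13 methyl (2RS,3S,4R,5S)-2-acetyl-3,6-bis[4-(benzyloxy)phenyl]-4,5-dimethylhexanoate; 18 N-methoxy-2-{2-[2-(4-methoxyphenyl)ethyl]-1,3-dioxolan-2-yl}-N-methylacetamide
Product: 19 methyl (2RS)-2-{(1S,2R,3S)-1,4-bis[4-(benzyloxy)phenyl]-2,3-dimethylbutyl}-6-{2-[2-(4-methoxyphenyl)ethyl]-1,3-dioxolan-2-yl}-3,5-dioxohexanoate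
Conditions: LiN(iPr)2 (2.3 equiv), THF, −78 → 0 °C; then 18 (1.2 equiv), −78 → 0 °C; aq. NH4Cl
Reagents that add atoms: none
Why: Acetoacetate dianion γ-acylation, in which double deprotonation (C2, then the acetyl methyl) leaves the terminal carbanion as the more basic site, and this adds to the Weinreb amide and stops at the chelated mono-adduct.

Step 12
Reactants: 19 methyl (2RS)-2-{(1S,2R,3S)-1,4-bis[4-(benzyloxy)phenyl]-2,3-dimethylbutyl}-6-{2-[2-(4-methoxyphenyl)ethyl]-1,3-dioxolan-2-yl}-3,5-dioxohexanoate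
Product: 20 methyl (2RS)-2-{(1S,2R,3S)-1,4-bis[4-(benzyloxy)phenyl]-2,3-dimethylbutyl}-9-(4-methoxyphenyl)-3,5,7-trioxononanoate (keto and enol forms)
Conditions: 2 M aq. HCl, THF, 0 °C → rt
Reagents that add atoms: water, O
Why: Mild acid-catalysed hydrolysis of the dioxolane should release the C7 ketone while benzyl and methyl ethers and the three stereocentres stay untouched.

Step 13
Reactants: 20 methyl (2RS)-2-{(1S,2R,3S)-1,4-bis[4-(benzyloxy)phenyl]-2,3-dimethylbutyl}-9-(4-methoxyphenyl)-3,5,7-trioxononanoate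
Product: 21 1-(3-{(1R,2R,3S)-1,4-bis[4-(benzyloxy)phenyl]-2,3-dimethylbutyl}-2,4,6-trihydroxyphenyl)-3-(4-methoxyphenyl)propan-1-one
Conditions: Mg(OMe)2 (6 equiv), MeOH, 65 °C; then 1 M aq. HCl, 0 °C
Reagents that add atoms: none
Why: Mg(OMe)2 should convert 20 into a chelated magnesium polyenolate whose C6 carbanion, flanked by the C5 and C7 carbonyls, adds to the ester carbonyl C1; loss of methoxide gives a 2-acylcyclohexane-1,3,5-trione that enolises to the phloroglucinol. The closest known reaction is the biomimetic Claisen (Dieckmann-type) cyclisation of 3,5,7-triketo esters to acylphloroglucinols. Ring A is closed in the 6-exo-trig mode, with the enolate carbon attacking an exocyclic C=O. No stereocentre is created: C2 becomes an arene carbon, and C1', C2' and C3' are not α to any carbonyl and cannot epimerise. The step needs C-acylation (C6 to C1) to win over the aldol mode (C2 to C7) and over lactonisation of an enol oxygen onto C1. The substituent on C2 makes the aldol adduct unable to dehydrate to an arene, so it can only revert; magnesium chelation favours C- over O-acylation; and aromatisation makes the Claisen path irreversible.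

Step 14
Reactants: 21 1-(3-{(1R,2R,3S)-1,4-bis[4-(benzyloxy)phenyl]-2,3-dimethylbutyl}-2,4,6-trihydroxyphenyl)-3-(4-methoxyphenyl)propan-1-one
Product: 22 1-{3-[(1R,2R,3S)-1,4-bis(4-hydroxyphenyl)-2,3-dimethylbutyl]-2,4,6-trihydroxyphenyl}-3-(4-methoxyphenyl)propan-1-one
Conditions: H2 (1 atm), Pd/C (10 wt%), EtOAc/MeOH, rt
Reagents that add atoms: none
Why: Hydrogenolysis of the two benzyl aryl ethers over Pd/C; the hydrogen-bonded ortho-hydroxyaryl ketone and the C–C bonded diarylmethine should resist reduction under these mild conditions.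

**Compound list**

1 | (4S)-4-isopropyl-3-propanoyl-1,3-oxazolidin-2-one | CCC(=O)N1[C@@H](C(C)C)COC1=O | starting material
2 | (4S,4'S)-3,3'-[(2R,3R)-2,3-dimethylbutanedioyl]bis(4-isopropyl-1,3-oxazolidin-2-one) | O=C([C@H](C)[C@@H](C)C(=O)N1[C@@H](C(C)C)COC1=O)N1[C@@H](C(C)C)COC1=O | intermediate
3 | (2R,3R)-2,3-dimethylbutane-1,4-diol | OC[C@H](C)[C@@H](C)CO | intermediate
4 | (5R,6R)-5,6-dimethyl-1,3,2-dioxathiepane 2-oxide | O=S1OC[C@H](C)[C@@H](C)CO1 | intermediate
5 | (5R,6R)-5,6-dimethyl-1,3,2-dioxathiepane 2,2-dioxide | O=S1(=O)OC[C@H](C)[C@@H](C)CO1 | intermediate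
6 | 4-(benzyloxy)phenylmagnesium bromide (THF solution) | Br[Mg]c1ccc(OCc2ccccc2)cc1 | starting material
7 | bromomagnesium (2R,3S)-4-[4-(benzyloxy)phenyl]-2,3-dimethylbutyl sulfate | Br[Mg+].[O-]S(=O)(=O)OC[C@H](C)[C@@H](C)Cc1ccc(OCc2ccccc2)cc1 | intermediate
8 | (2R,3S)-4-[4-(benzyloxy)phenyl]-2,3-dimethylbutan-1-ol | OC[C@H](C)[C@@H](C)Cc1ccc(OCc2ccccc2)cc1 | intermediate
9 | (2R,3S)-4-[4-(benzyloxy)phenyl]-2,3-dimethylbutanal | O=C[C@H](C)[C@@H](C)Cc1ccc(OCc2ccccc2)cc1 | intermediate
10 | methyl (2E,4R,5S)-6-[4-(benzyloxy)phenyl]-4,5-dimethylhex-2-enoate | COC(=O)/C=C/[C@H](C)[C@@H](C)Cc1ccc(OCc2ccccc2)cc1 | intermediate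
11 | 4-(benzyloxy)phenylboronic acid | OB(O)c1ccc(OCc2ccccc2)cc1 | starting material
12 | methyl (3R,4R,5S)-3,6-bis[4-(benzyloxy)phenyl]-4,5-dimethylhexanoate | COC(=O)C[C@@H](c1ccc(OCc2ccccc2)cc1)[C@H](C)[C@@H](C)Cc1ccc(OCc2ccccc2)cc1 | intermediate
13 | methyl (2RS,3S,4R,5S)-2-acetyl-3,6-bis[4-(benzyloxy)phenyl]-4,5-dimethylhexanoate | COC(=O)C(C(C)=O)[C@@H](c1ccc(OCc2ccccc2)cc1)[C@H](C)[C@@H](C)Cc1ccc(OCc2ccccc2)cc1 | intermediate
14 | 3-(4-methoxyphenyl)propanoic acid | COc1ccc(CCC(=O)O)cc1 | starting material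
15 | 1-(1H-imidazol-1-yl)-3-(4-methoxyphenyl)propan-1-one | COc1ccc(CCC(=O)n2ccnc2)cc1 | intermediate
16 | methyl 5-(4-methoxyphenyl)-3-oxopentanoate | COC(=O)CC(=O)CCc1ccc(OC)cc1 | intermediate
17 | methyl 2-{2-[2-(4-methoxyphenyl)ethyl]-1,3-dioxolan-2-yl}acetate | COC(=O)CC1(CCc2ccc(OC)cc2)OCCO1 | intermediate
18 | N-methoxy-2-{2-[2-(4-methoxyphenyl)ethyl]-1,3-dioxolan-2-yl}-N-methylacetamide | CON(C)C(=O)CC1(CCc2ccc(OC)cc2)OCCO1 | intermediate
19 | methyl (2RS)-2-{(1S,2R,3S)-1,4-bis[4-(benzyloxy)phenyl]-2,3-dimethylbutyl}-6-{2-[2-(4-methoxyphenyl)ethyl]-1,3-dioxolan-2-yl}-3,5-dioxohexanoate | COC(=O)C(C(=O)CC(=O)CC1(CCc2ccc(OC)cc2)OCCO1)[C@@H](c1ccc(OCc2ccccc2)cc1)[C@H](C)[C@@H](C)Cc1ccc(OCc2ccccc2)cc1 | intermediate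
20 | methyl (2RS)-2-{(1S,2R,3S)-1,4-bis[4-(benzyloxy)phenyl]-2,3-dimethylbutyl}-9-(4-methoxyphenyl)-3,5,7-trioxononanoate | COC(=O)C(C(=O)CC(=O)CC(=O)CCc1ccc(OC)cc1)[C@@H](c1ccc(OCc2ccccc2)cc1)[C@H](C)[C@@H](C)Cc1ccc(OCc2ccccc2)cc1 | intermediate
21 | 1-(3-{(1R,2R,3S)-1,4-bis[4-(benzyloxy)phenyl]-2,3-dimethylbutyl}-2,4,6-trihydroxyphenyl)-3-(4-methoxyphenyl)propan-1-one | COc1ccc(CCC(=O)c2c(O)cc(O)c([C@@H](c3ccc(OCc4ccccc4)cc3)[C@H](C)[C@@H](C)Cc3ccc(OCc4ccccc4)cc3)c2O)cc1 | intermediate
22 | 1-{3-[(1R,2R,3S)-1,4-bis(4-hydroxyphenyl)-2,3-dimethylbutyl]-2,4,6-trihydroxyphenyl}-3-(4-methoxyphenyl)propan-1-one | COc1ccc(CCC(=O)c2c(O)cc(O)c([C@@H](c3ccc(O)cc3)[C@H](C)[C@@H](C)Cc3ccc(O)cc3)c2O)cc1 | target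

**Step count and risks**

Total step count: 14. Longest linear sequence: 11 steps (steps 1–7 and 11–14); steps 8–10 build the Weinreb amide 18 in parallel.

Steps most likely to fail:

Step 13. Lactonisation of the C5 enol oxygen onto the ester, or retro-Claisen methanolysis of the polyketone, may outrun C-acylation at the crowded ester carbon.

Step 6. The γ-branch may slow insertion, or the bias of the existing C2' centre may oppose the ligand and erode facial selectivity. The fallback sets out from 10 and returns at 12; it replaces catalyst control by a covalently bound auxiliary. Saponification of 10 (LiOH, THF/H2O) would give (2E,4R,5S)-6-[4-(benzyloxy)phenyl]-4,5-dimethylhex-2-enoic acid F1. The mixed pivalic anhydride (PivCl, Et3N) would be coupled with lithiated (R)-4-phenyl-1,3-oxazolidin-2-one to give (4R)-3-{(2E,4R,5S)-6-[4-(benzyloxy)phenyl]-4,5-dimethylhex-2-enoyl}-4-phenyl-1,3-oxazolidin-2-one F2. CuBr·SMe2-mediated conjugate addition of 6 (THF, −40 → −10 °C) to the chelated s-cis imide, anti to the phenyl group, should deliver the aryl group to the same β-si face and give (4R)-3-{(3R,4R,5S)-3,6-bis[4-(benzyloxy)phenyl]-4,5-dimethylhexanoyl}-4-phenyl-1,3-oxazolidin-2-one F3. Methanolysis (NaOMe, MeOH, 0 °C) would give 12.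

Step 12. Under acid the freed 3,5,7-triketone may cyclodehydrate to a 4-pyranone, or the ketal may resist hydrolysis under conditions mild enough to avoid this. The fallback sets out from 13 and 14 and returns at 20; it never protects C7 and works under basic conditions only. γ-Acetylation of the dianion of 13 (LiN(iPr)2, 2.3 equiv; MeC(O)N(OMe)Me) would give methyl (2RS)-2-{(1S,2R,3S)-1,4-bis[4-(benzyloxy)phenyl]-2,3-dimethylbutyl}-3,5-dioxohexanoate F4. Acid 14 (1,1'-carbonyldiimidazole; MeNHOMe·HCl) would give N-methoxy-3-(4-methoxyphenyl)-N-methylpropanamide F5. The trianion of F4 (LiN(iPr)2, 3.3 equiv, THF, 0 °C) would be acylated at its terminal methyl carbanion by F5 (polyketide-type polyanion acylation) and should give 20 after cold acidic work-up.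

**Further compounds**

F1 | step 6 | (2E,4R,5S)-6-[4-(benzyloxy)phenyl]-4,5-dimethylhex-2-enoic acid | OC(=O)/C=C/[C@H](C)[C@@H](C)Cc1ccc(OCc2ccccc2)cc1
F2 | step 6 | (4R)-3-{(2E,4R,5S)-6-[4-(benzyloxy)phenyl]-4,5-dimethylhex-2-enoyl}-4-phenyl-1,3-oxazolidin-2-one | O=C(/C=C/[C@H](C)[C@@H](C)Cc1ccc(OCc2ccccc2)cc1)N1[C@H](c2ccccc2)COC1=O
F3 | step 6 | (4R)-3-{(3R,4R,5S)-3,6-bis[4-(benzyloxy)phenyl]-4,5-dimethylhexanoyl}-4-phenyl-1,3-oxazolidin-2-one | O=C(C[C@@H](c1ccc(OCc2ccccc2)cc1)[C@H](C)[C@@H](C)Cc1ccc(OCc2ccccc2)cc1)N1[C@H](c2ccccc2)COC1=O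
F4 | step 12 | methyl (2RS)-2-{(1S,2R,3S)-1,4-bis[4-(benzyloxy)phenyl]-2,3-dimethylbutyl}-3,5-dioxohexanoate | COC(=O)C(C(=O)CC(C)=O)[C@@H](c1ccc(OCc2ccccc2)cc1)[C@H](C)[C@@H](C)Cc1ccc(OCc2ccccc2)cc1
F5 | step 12 | N-methoxy-3-(4-methoxyphenyl)-N-methylpropanamide | COc1ccc(CCC(=O)N(C)OC)cc1
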